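In the first minutes the runs say little: target reads 2% in dawn at 2.00 min and 3% in autumn at 1.50 min, against a scatter of 2 percentage points. So I read both runs at 25.0 min, where the signal stands clear of the scatter: 19% in dawn and 29% in autumn.

the same everywhere: solid electrophile 0.050 M

| flask | nucleophile | remark | time |
|---|---|---|---|
| dawn | 0.84 equiv | run made earlier |  |
| autumn | 1.8 equiv | run made earlier |  |
| maple | 1.00 equiv |  | 25 min |
| elm | 2.00 equiv |  | 25 min |

- dawn (time / min: solid electrophile / %, target / %): 2.00: 94, 2; 3.00: 94, 2; 6.00: 81, 1; 10.0: 69, 5; 15.0: 56, 9; 25.0: 45, 19
- autumn (time / min: solid electrophile / %, target / %): 1.50: 93, 3; 5.00: 86, 7; 8.00: 76, 3; 15.0: 54, 16; 20.0: 46, 23; 25.0: 33, 29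

(each reading ± 2 percentage points)

- at the start none of the solid electrophile is in solution
- what has only dissolved of solid electrophile counts as not reacted

- part of the solid electrophile that has reacted (what has only dissolved counts as not reacted) at the end, maple
- part of the solid electrophile that has reacted (what has only dissolved counts as not reacted) at the end, elm
- what raising the equivalents of nucleophile from its lowest to its highest value here does to the part of the solid electrophile that has reacted (what has only dissolved counts as not reacted) (changes below 5 percentage points count as none) (it rises / it falls / no change)

I turn the trend round and ask what would make raising the nucleophile from 1.00 equiv to 2.00 equiv change nothing. The slope of log target against log equivalents, from dawn to autumn, is 0.555, with an uncertainty of 0.165 from the scatter. This apparent order n is the number I carry.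

Scaled from dawn by n, target is 20.9% at 1.00 equiv, and scaled on to 2.00 equiv it is 30.7%. These two values of target are my estimates for the part reacted, and they run low if reaction makes anything besides target. A rise under 5 points would need n below 0.309. The runs put n higher than that, by 1.49 uncertainties, so I expect a rise.

The forecast gives 21.5% for maple and 31% for elm, and says it rises, on the ground “So reacted is approximately target, assuming no hidden by-products”.

The flask gives 26.8% for maple and 44.6% for elm: it rises, by 18 points.

    electrophile + nucleophile → acid set free + target (k = 4.40 L mol⁻¹ min⁻¹)
    nucleophile + acid set free ⇌ protonated nucleophile, settled at all times (K = 1.90 × 10⁵ L mol⁻¹)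
    target ⇌ isomer of the product (K = 7.20, k = 0.0380 min⁻¹)
    solid electrophile ⇌ electrophile, rate k4*(cs4 - [electrophile]) while solid is left; crystals form when [electrophile] > cs4 (solubility = 30.0 mM, k = 0.0640 min⁻¹)
    nucleophile ⇌ dormant form (K = 2.10, k = 1.70 min⁻¹)

The part reacted in elm stands above its target: at 25.0 min that flask holds target 30.4% and isomer of the product 14.1%. Carried from maple's result, n gives elm 39.4%, against 44.6%. The neighbouring flask is maple with 1.70 equiv of nucleophile; the same reckoning gives it 36.0%, and its result is 40.0%.

(All runs are simulated with made-up constants; the scatter is artificial.)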